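Read at 8.00 d, the last reading of both earlier runs, the west flask held 24% target and the south-west flask 51%, and the meeting opened on these two figures.

| flask | electrophile | nucleophile | protic impurity | remark | time |
|---|---|---|---|---|---|
| west | 0.13 M | 0.16 M | 0.13 M | run made earlier |  |
| south-west | 0.13 M | 0.35 M | 0.13 M | run made earlier |  |
| midnight | 0.13 M | 0.140 M | 0.130 M |  | 10 d |
| dusk | 0.13 M | 0.190 M | 0.130 M |  | 10 d |
| spring | 0.13 M | 0.240 M | 0.130 M |  | 10 d |

| run | time / d | electrophile / % | target / % |
|---|---|---|---|
| west | 0.625 | 87 | 14 |
| west | 0.833 | 87 | 14 |
| west | 1.67 | 81 | 18 |
| west | 2.50 | 83 | 20 |
| west | 4.00 | 78 | 24 |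
| west | 8.00 | 76 | 24 |
| south-west | 0.625 | 72 | 26 |
| south-west | 0.833 | 71 | 28 |
| south-west | 1.67 | 58 | 36 |
| south-west | 2.50 | 57 | 42 |
| south-west | 4.00 | 54 | 45 |
| south-west | 8.00 | 46 | 51 |

(standard deviation of a reading: 2 percentage points)



- part of the electrophile that has reacted at the end, midnight
- part of the electrophile that has reacted at the end, dusk
- part of the electrophile that has reacted at the end, spring
- what raising the concentration of nucleophile from its lowest to its highest value here does to the part of the electrophile that has reacted (changes below 5 percentage points count as none) (it falls / it rises / no change)

I, keeping these minutes, argued that the two readings become nearly one number when turned into moles of target per mole of nucleophile charged: 19.5% in west and 18.9% in south-west. Their mean, 19.2%, I named the capture share, the target made per nucleophile charged, and I proposed replacing the curve of target against nucleophile by a straight line of that slope through zero.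

I then checked what the mean costs. The gap between the two shares, 0.60 percentage points, is smaller than the 1.6 points that the scatter puts on the west share. The readings also stop short of 10 d. West read 24% at 4.00 d and 24% at 8.00 d, while the south-west reading gained 6 points between those times. Carried on at that mean rate, south-west would add 3 points, which is below the 5 points that counts as a change, so I left it as an error and did not correct for it.

For midnight, dusk and spring my line gives 20.7%, 28.1% and 35.5%, a rise of 15 points.

The forecaster reported 21%, 30% and 38%, with the trend "it rises", on the ground that “Plateaus depending on nucleophile look more like a reversible addition”. At spring my figure is lower than the forecast's by 2.5 points, and the meeting recorded both.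

    nucleophile ⇌ dormant form (K = 13.0, k = 0.0140 h⁻¹)
    nucleophile + protic impurity → quenched reagent (k = 0.180 L mol⁻¹ h⁻¹)
    electrophile + nucleophile → acid set free + target (k = 0.0760 L mol⁻¹ h⁻¹)
    nucleophile + acid set free ⇌ protonated nucleophile, settled at all times (K = 1200 L mol⁻¹)

Midnight, dusk and spring give 21.5%, 29.0% and 36.4%, so with more nucleophile the part reacted: it rises, a change of 15 points. The forecast stands, and my line falls 0.90 points short at spring. Reckoned back, the capture share is 20.0% at midnight and 19.7% at spring. Nucleophile is the limiting reagent at midnight, with 1.1% of its charge free after 10.0 d. A neighbour of midnight charged with 0.56 M of nucleophile should reach 82.8% by the same share. It reaches 77.2%, a share of 17.9%, with 22.8% of its electrophile left.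

The readings come from a simulation on assumed constants; scatter was added.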